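**Plan**

- Ring A bears oxygen on every second ring carbon (OMe, OH, OH) and carbon groups on the three carbons between them (isovaleryl, methyl, the CH2 bridge). This is the pattern of a folded 3,5,7-trioxygenated decanoate, so ring A is cut between the isovaleryl-bearing carbon and the neighbouring hydroxyl-bearing carbon next to the bridge (a Claisen bond).
- The open chain is cut further at C2–CH2(ring B) (enolate benzylation), at C2–C3 (acylation of Meldrum's acid) and at C6–C7 (vinylogous aldol addition).
- Forward: ring B is finished first from 2-methylphloroglucinol (formylation, para-O-methylation directed by the formyl group, acylation, benzylation, CHO to CH2Br). The chain is built from methyl 2-methylacetoacetate, 3-methylbutanal and Meldrum's acid, the two parts are joined by C-benzylation, C7 is oxidised, ring A is closed last and the benzyl ethers are removed.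
- Stereochemistry: the target has no stereocentre. The carbinol and C2 centres of the intermediates are racemic and disappear on oxidation and aromatisation. The E enol ether comes from the acid-equilibrated enol ether 11.

Key step: step 14

Assumption: enol ether 11 is used as its E isomer (C4 methyl cis to the ester) after distillation. Compounds 15, 16 and 19 are racemic, 20 and 21 are mixtures of racemic diastereomers, and 22 is racemic at the enolisable C2; none of this affects the target.

Remark on the design: the C7 ketone is carried as a silyl-protected alcohol until after the benzylation. An activated 3-methoxy-5-oxo-2-enoic acid would close to a 4-methoxy-2-pyranone, and a free 3,7-diketone would offer a second acidic methylene to the benzyl bromide. Ring B is protected as benzyl ethers so that the last step is a neutral hydrogenolysis.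

**Route**

Step 1
Reactants: 1 2-methylphloroglucinol
Product: 3 2,4,6-trihydroxy-3-methylbenzaldehyde, via aryl iminium chloride 2 (not isolated)
Conditions: POCl3, DMF, EtOAc, 0 °C to rt; then H2O, 50 °C
Reagents that add atoms: N,N-dimethylformamide CN(C)C=O; water O
Why: Vilsmeier–Haack formylation of the strongly activated arene at one of its two equivalent free positions, followed by hydrolysis of iminium salt 2, should give the mono-aldehyde.

Step 2
Reactants: 3 2,4,6-trihydroxy-3-methylbenzaldehyde
Product: 4 2,6-dihydroxy-4-methoxy-3-methylbenzaldehyde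
Conditions: MeI (1 equiv), K2CO3 (1 equiv), acetone, 0 °C to rt
Reagents that add atoms: iodomethane CI
Why: Williamson etherification should occur at the hydroxyl para to the formyl group, which is the most acidic and the only one not hydrogen-bonded to the aldehyde, so the methoxy group ends up next to the ring methyl group.

Step 3
Reactants: 4 2,6-dihydroxy-4-methoxy-3-methylbenzaldehyde; 5 isobutyryl chloride
Product: 6 2,6-dihydroxy-4-methoxy-3-methyl-5-(2-methylpropanoyl)benzaldehyde
Conditions: AlCl3, CH2Cl2/MeNO2, 0 °C to rt; then cold 1 M HCl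
Reagents that add atoms: none
Why: Friedel–Crafts acylation can only take place at the single unsubstituted ring carbon, which is still activated by three oxygen substituents, and the low temperature should spare the methyl ether.

Step 4
Reactants: 6 2,6-dihydroxy-4-methoxy-3-methyl-5-(2-methylpropanoyl)benzaldehyde
Product: 7 2,6-bis(benzyloxy)-4-methoxy-3-methyl-5-(2-methylpropanoyl)benzaldehyde
Conditions: BnBr, K2CO3, DMF, 60 °C
Reagents that add atoms: benzyl bromide BrCc1ccccc1
Why: Double Williamson benzylation in a dipolar aprotic solvent with heating should also reach the hydroxyl that is hydrogen-bonded to both carbonyl groups.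

Step 5
Reactants: 7 2,6-bis(benzyloxy)-4-methoxy-3-methyl-5-(2-methylpropanoyl)benzaldehyde
Product: 8 1-[2,4-bis(benzyloxy)-3-(hydroxymethyl)-6-methoxy-5-methylphenyl]-2-methylpropan-1-one
Conditions: NaBH4, THF/MeOH, 0 °C
Reagents that add atoms: none
Why: Hydride reduction with NaBH4 should be chemoselective for the aldehyde because the aryl isopropyl ketone is flanked by two ortho substituents and is far less electrophilic.

Step 6
Reactants: 8 1-[2,4-bis(benzyloxy)-3-(hydroxymethyl)-6-methoxy-5-methylphenyl]-2-methylpropan-1-one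
Product: 9 1-[2,4-bis(benzyloxy)-3-(bromomethyl)-6-methoxy-5-methylphenyl]-2-methylpropan-1-one
Conditions: CBr4, PPh3, CH2Cl2, 0 °C; short silica pad, used at once
Reagents that add atoms: tetrabromomethane BrC(Br)(Br)Br
Why: The Appel reaction converts the benzylic alcohol into the bromide under neutral conditions that an electron-rich, easily ionised benzylic system tolerates.

Step 7
Reactants: 10 methyl 2-methylacetoacetate
Product: 11 methyl (E)-3-methoxy-2-methylbut-2-enoate
Conditions: HC(OMe)3, cat. H2SO4, rt; distillation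
Reagents that add atoms: trimethyl orthoformate COC(OC)OC
Why: Acid-catalysed enol ether formation with the orthoester (dimethyl ketal, then loss of methanol) should give the conjugated E isomer as the main, distillable product.

Step 8
Reactants: 11 methyl (E)-3-methoxy-2-methylbut-2-enoate; 12 3-methylbutanal
Product: 15 racemic methyl (E)-5-[(tert-butyldimethylsilyl)oxy]-3-methoxy-2,7-dimethyloct-2-enoate, via lithium dienolate 13 (not isolated), via lithium aldolate 14 (not isolated)
Conditions: LiN(i-Pr)2, THF, −78 °C; 12, −78 °C; TBSOTf, −78 to −40 °C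
Reagents that add atoms: tert-butyldimethylsilyl trifluoromethanesulfonate CC(C)(C)[Si](C)(C)OS(=O)(=O)C(F)(F)F
Why: Deprotonation of the γ-methyl group cis to the ester gives the dienolate, whose vinylogous aldol addition through the γ-carbon retains the alkene geometry, and silylation of the cold aldolate blocks its lactonisation onto the cis ester; the new carbinol centre is racemic and is removed in step 13.

Step 9
Reactants: 15 racemic methyl (E)-5-[(tert-butyldimethylsilyl)oxy]-3-methoxy-2,7-dimethyloct-2-enoate
Product: 16 racemic (E)-5-[(tert-butyldimethylsilyl)oxy]-3-methoxy-2,7-dimethyloct-2-enoic acid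
Conditions: LiOH, THF/MeOH/H2O, 50 °C; then 1 M HCl to pH 4, 0 °C
Reagents that add atoms: lithium hydroxide [Li+].[OH-]
Why: Saponification of the hindered β-methoxyacrylate needs gentle heating, which the secondary silyl ether should survive, and careful acidification keeps the enol ether intact.

Step 10
Reactants: 16 racemic (E)-5-[(tert-butyldimethylsilyl)oxy]-3-methoxy-2,7-dimethyloct-2-enoic acid; 17 Meldrum's acid
Product: 19 racemic methyl (E)-7-[(tert-butyldimethylsilyl)oxy]-5-methoxy-4,9-dimethyl-3-oxodec-4-enoate, via acyl Meldrum's acid 18 (not isolated)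
Conditions: DCC, DMAP, CH2Cl2, 0 °C to rt; then MeOH, reflux
Reagents that add atoms: methanol CO
Why: Carbodiimide-mediated C-acylation of Meldrum's acid followed by thermal methanolysis through the acylketene is the standard β-keto ester synthesis from a carboxylic acid and leaves the silyl ether untouched.

Step 11
Reactants: 19 racemic methyl (E)-7-[(tert-butyldimethylsilyl)oxy]-5-methoxy-4,9-dimethyl-3-oxodec-4-enoate; 9 1-[2,4-bis(benzyloxy)-3-(bromomethyl)-6-methoxy-5-methylphenyl]-2-methylpropan-1-one
Product: 20 methyl (E)-2-{[2,6-bis(benzyloxy)-4-methoxy-3-methyl-5-(2-methylpropanoyl)phenyl]methyl}-7-[(tert-butyldimethylsilyl)oxy]-5-methoxy-4,9-dimethyl-3-oxodec-4-enoate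
Conditions: K2CO3, acetone, rt
Reagents that add atoms: none
Why: SN2 C-alkylation of the potassium enolate of the β-keto ester should occur only at C2, the single acidic position while C7 is still a silyl ether, and without strong base the aryl ketone of ring B is not enolised.

Step 12
Reactants: 20 methyl (E)-2-{[2,6-bis(benzyloxy)-4-methoxy-3-methyl-5-(2-methylpropanoyl)phenyl]methyl}-7-[(tert-butyldimethylsilyl)oxy]-5-methoxy-4,9-dimethyl-3-oxodec-4-enoate
Product: 21 methyl (E)-2-{[2,6-bis(benzyloxy)-4-methoxy-3-methyl-5-(2-methylpropanoyl)phenyl]methyl}-7-hydroxy-5-methoxy-4,9-dimethyl-3-oxodec-4-enoate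
Conditions: HF·pyridine, pyridine, THF, 0 °C to rt
Reagents that add atoms: none
Why: Fluoride-mediated cleavage of the silyl ether under pyridine-buffered conditions should free the C7 alcohol without hydrolysing the enol ether.

Step 13
Reactants: 21 methyl (E)-2-{[2,6-bis(benzyloxy)-4-methoxy-3-methyl-5-(2-methylpropanoyl)phenyl]methyl}-7-hydroxy-5-methoxy-4,9-dimethyl-3-oxodec-4-enoate
Product: 22 methyl (E)-2-{[2,6-bis(benzyloxy)-4-methoxy-3-methyl-5-(2-methylpropanoyl)phenyl]methyl}-5-methoxy-4,9-dimethyl-3,7-dioxodec-4-enoate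
Conditions: Dess–Martin periodinane, pyridine, CH2Cl2, 0 °C to rt
Reagents that add atoms: none
Why: Dess–Martin oxidation of the secondary alcohol under buffered, non-basic conditions should give the C7 ketone without triggering premature cyclisation.

Step 14
Reactants: 22 methyl (E)-2-{[2,6-bis(benzyloxy)-4-methoxy-3-methyl-5-(2-methylpropanoyl)phenyl]methyl}-5-methoxy-4,9-dimethyl-3,7-dioxodec-4-enoate
Product: 23 1-[3-({2,6-bis(benzyloxy)-4-methoxy-3-methyl-5-(2-methylpropanoyl)phenyl}methyl)-2,4-dihydroxy-6-methoxy-5-methylphenyl]-3-methylbutan-1-one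
Conditions: Mg(OMe)2 (excess), MeOH, reflux; then cold 1 M HCl
Reagents that add atoms: none
Why: Mg(OMe)2 converts the β-keto ester into its chelated magnesium enolate and, in equilibrium, deprotonates the C6 methylene, which is flanked by the C7 isovaleryl ketone and is vinylogous to the C3 ketone through the C4=C5 enol ether; this extended enolate adds through C6 to the C1 ester carbonyl, methoxide leaves, and the resulting 2-acylcyclohexenedione enolises twice to the aromatic ring A. The closest known reaction type is the Claisen (Dieckmann-type) cyclisation of 3,5,7-trioxoalkanoates and their enol ethers to acylphloroglucinols under magnesium alkoxides. Ring A closes in a 6-(enolexo)-exo-trig mode by forming the bond between the acyl-bearing carbon and the hydroxyl-bearing carbon next to the bridge. No stereocentre is created, and the racemic C2 centre is erased on aromatisation. The step needs C-acylation at C1 to win over aldol addition of C2 to the C7 ketone, over pyranone formation and over retro-Claisen cleavage: the aldol adduct has a quaternary benzyl-bearing carbon, cannot aromatise and reverts, the methyl enol ether at C5 removes the oxygen nucleophile needed for a pyranone and fixes the methoxy group between the methyl- and acyl-bearing carbons, and magnesium chelation shields the C3 carbonyl from methoxide. The C4=C5 geometry is not critical, because the bond can rotate in the extended enolate.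

Step 15
Reactants: 23 1-[3-({2,6-bis(benzyloxy)-4-methoxy-3-methyl-5-(2-methylpropanoyl)phenyl}methyl)-2,4-dihydroxy-6-methoxy-5-methylphenyl]-3-methylbutan-1-one
Product: 24 1-[3-({2,6-dihydroxy-4-methoxy-3-methyl-5-(2-methylpropanoyl)phenyl}methyl)-2,4-dihydroxy-6-methoxy-5-methylphenyl]-3-methylbutan-1-one (CNP0265841.0)
Conditions: H2 (1 atm), 10% Pd/C, EtOAc, rt
Reagents that add atoms: none
Why: Hydrogenolysis of the two benzyl aryl ethers over palladium under neutral conditions should leave the aryl ketones, the methyl ethers and the diarylmethane bridge unchanged.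

**Compound list**

1 | 2-methylphloroglucinol (2-methylbenzene-1,3,5-triol) | Cc1c(O)cc(O)cc1O | starting material
2 | (2,4,6-trihydroxy-3-methylbenzylidene)dimethyliminium chloride | C[N+](C)=Cc1c(O)cc(O)c(C)c1O.[Cl-] | intermediate
3 | 2,4,6-trihydroxy-3-methylbenzaldehyde | Cc1c(O)cc(O)c(C=O)c1O | intermediate
4 | 2,6-dihydroxy-4-methoxy-3-methylbenzaldehyde | COc1cc(O)c(C=O)c(O)c1C | intermediate
5 | isobutyryl chloride (2-methylpropanoyl chloride) | CC(C)C(Cl)=O | starting material
6 | 2,6-dihydroxy-4-methoxy-3-methyl-5-(2-methylpropanoyl)benzaldehyde | COc1c(C)c(O)c(C=O)c(O)c1C(=O)C(C)C | intermediate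
7 | 2,6-bis(benzyloxy)-4-methoxy-3-methyl-5-(2-methylpropanoyl)benzaldehyde | COc1c(C)c(OCc2ccccc2)c(C=O)c(OCc2ccccc2)c1C(=O)C(C)C | intermediate
8 | 1-[2,4-bis(benzyloxy)-3-(hydroxymethyl)-6-methoxy-5-methylphenyl]-2-methylpropan-1-one | COc1c(C)c(OCc2ccccc2)c(CO)c(OCc2ccccc2)c1C(=O)C(C)C | intermediate
9 | 1-[2,4-bis(benzyloxy)-3-(bromomethyl)-6-methoxy-5-methylphenyl]-2-methylpropan-1-one | COc1c(C)c(OCc2ccccc2)c(CBr)c(OCc2ccccc2)c1C(=O)C(C)C | intermediate
10 | methyl 2-methylacetoacetate (methyl 2-methyl-3-oxobutanoate) | CC(=O)C(C)C(=O)OC | starting material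
11 | methyl (E)-3-methoxy-2-methylbut-2-enoate | C/C(OC)=C(/C)C(=O)OC | intermediate
12 | 3-methylbutanal (isovaleraldehyde) | CC(C)CC=O | starting material
13 | lithium 1,3-dimethoxy-2-methylbuta-1,3-dien-1-olate (dienolate of 11) | C=C(OC)C(C)=C([O-])OC.[Li+] | intermediate
14 | lithium alkoxide of racemic methyl (E)-5-hydroxy-3-methoxy-2,7-dimethyloct-2-enoate | CC(C)CC([O-])C/C(OC)=C(/C)C(=O)OC.[Li+] | intermediate
15 | racemic methyl (E)-5-[(tert-butyldimethylsilyl)oxy]-3-methoxy-2,7-dimethyloct-2-enoate | CC(C)CC(O[Si](C)(C)C(C)(C)C)C/C(OC)=C(/C)C(=O)OC | intermediate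
16 | racemic (E)-5-[(tert-butyldimethylsilyl)oxy]-3-methoxy-2,7-dimethyloct-2-enoic acid | CC(C)CC(O[Si](C)(C)C(C)(C)C)C/C(OC)=C(/C)C(O)=O | intermediate
17 | Meldrum's acid (2,2-dimethyl-1,3-dioxane-4,6-dione) | CC1(C)OC(=O)CC(=O)O1 | starting material
18 | 5-{(E)-5-[(tert-butyldimethylsilyl)oxy]-3-methoxy-2,7-dimethyloct-2-enoyl}-2,2-dimethyl-1,3-dioxane-4,6-dione (drawn as the keto tautomer) | CC(C)CC(O[Si](C)(C)C(C)(C)C)C/C(OC)=C(/C)C(=O)C1C(=O)OC(C)(C)OC1=O | intermediate
19 | racemic methyl (E)-7-[(tert-butyldimethylsilyl)oxy]-5-methoxy-4,9-dimethyl-3-oxodec-4-enoate | CC(C)CC(O[Si](C)(C)C(C)(C)C)C/C(OC)=C(/C)C(=O)CC(=O)OC | intermediate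
20 | methyl (E)-2-{[2,6-bis(benzyloxy)-4-methoxy-3-methyl-5-(2-methylpropanoyl)phenyl]methyl}-7-[(tert-butyldimethylsilyl)oxy]-5-methoxy-4,9-dimethyl-3-oxodec-4-enoate (diastereomer mixture, racemic) | CC(C)CC(O[Si](C)(C)C(C)(C)C)C/C(OC)=C(/C)C(=O)C(Cc1c(OCc2ccccc2)c(C)c(OC)c(C(=O)C(C)C)c1OCc1ccccc1)C(=O)OC | intermediate
21 | methyl (E)-2-{[2,6-bis(benzyloxy)-4-methoxy-3-methyl-5-(2-methylpropanoyl)phenyl]methyl}-7-hydroxy-5-methoxy-4,9-dimethyl-3-oxodec-4-enoate (diastereomer mixture, racemic; may equilibrate with its six-membered hemiketal) | CC(C)CC(O)C/C(OC)=C(/C)C(=O)C(Cc1c(OCc2ccccc2)c(C)c(OC)c(C(=O)C(C)C)c1OCc1ccccc1)C(=O)OC | intermediate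
22 | methyl (E)-2-{[2,6-bis(benzyloxy)-4-methoxy-3-methyl-5-(2-methylpropanoyl)phenyl]methyl}-5-methoxy-4,9-dimethyl-3,7-dioxodec-4-enoate (racemic at C2) | CC(C)CC(=O)C/C(OC)=C(/C)C(=O)C(Cc1c(OCc2ccccc2)c(C)c(OC)c(C(=O)C(C)C)c1OCc1ccccc1)C(=O)OC | intermediate
23 | 1-[3-({2,6-bis(benzyloxy)-4-methoxy-3-methyl-5-(2-methylpropanoyl)phenyl}methyl)-2,4-dihydroxy-6-methoxy-5-methylphenyl]-3-methylbutan-1-one | COc1c(C)c(O)c(Cc2c(OCc3ccccc3)c(C)c(OC)c(C(=O)C(C)C)c2OCc2ccccc2)c(O)c1C(=O)CC(C)C | intermediate
24 | 1-[3-({2,6-dihydroxy-4-methoxy-3-methyl-5-(2-methylpropanoyl)phenyl}methyl)-2,4-dihydroxy-6-methoxy-5-methylphenyl]-3-methylbutan-1-one (CNP0265841.0) | COc1c(C)c(O)c(Cc2c(O)c(C)c(OC)c(C(=O)C(C)C)c2O)c(O)c1C(=O)CC(C)C | target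

**Step count**

Total steps: 15. Longest linear sequence: 11 steps (steps 1 to 6, then 11 to 15).

**Steps most likely to fail**

1. Step 14 (key step). The C1 ester is part of the magnesium enolate of the β-keto ester and sits next to the crowded benzyl-bearing carbon. C-acylation may therefore be slower than methoxide-induced retro-Claisen cleavage of the C2–C3 bond. Fallback: close ring A before the bridge is attached. Setting out from 19, the silyl ether is cleaved with HF·pyridine to methyl (E)-7-hydroxy-5-methoxy-4,9-dimethyl-3-oxodec-4-enoate F1. Dess–Martin oxidation gives methyl (E)-5-methoxy-4,9-dimethyl-3,7-dioxodec-4-enoate F2. This unbranched chain is the classical substrate type for the magnesium alkoxide Claisen cyclisation and is folded with Mg(OMe)2 in methanol to 1-(4,6-dihydroxy-2-methoxy-3-methylphenyl)-3-methylbutan-1-one F3. Friedel–Crafts benzylation of its only free ring carbon with benzylic alcohol 8 (cat. p-TsOH, CH2Cl2) brings the route back at 23.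

2. Step 8. The lithium aldolate may lactonise onto the cis ester before it is silylated, and some α-attack of the dienolate may compete. Fallback: accept the lactone and reopen it. Setting out from 11 and 12, the aldolate is allowed to warm so that it closes to 4-methoxy-3-methyl-6-(2-methylpropyl)-5,6-dihydro-2H-pyran-2-one F4. Saponification with one equivalent of KOH in aqueous methanol gives potassium (E)-5-hydroxy-3-methoxy-2,7-dimethyloct-2-enoate F5. The dried salt is silylated on both oxygens (TBSCl, imidazole, DMF) to tert-butyldimethylsilyl (E)-5-[(tert-butyldimethylsilyl)oxy]-3-methoxy-2,7-dimethyloct-2-enoate F6. Selective cleavage of the silyl ester (K2CO3, MeOH/THF/H2O, then pH 4) brings the route back at acid 16.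

3. Step 6 (and the alkylation of step 11 that depends on it). The electron-rich benzylic bromide may ionise, leading to self-condensation or solvolysis during its preparation and to O-alkylation of the enolate. Fallback: form the C2–C3 bond, not the C2–CH2 bond, at the joining stage. Setting out from aldehyde 7 and Meldrum's acid 17, Knoevenagel condensation (cat. L-proline, EtOH, rt) gives 5-{[2,6-bis(benzyloxy)-4-methoxy-3-methyl-5-(2-methylpropanoyl)phenyl]methylidene}-2,2-dimethyl-1,3-dioxane-4,6-dione F7. It is reduced in the same flask by Hantzsch ester to 5-{[2,6-bis(benzyloxy)-4-methoxy-3-methyl-5-(2-methylpropanoyl)phenyl]methyl}-2,2-dimethyl-1,3-dioxane-4,6-dione F8. Refluxing methanol opens it to the half ester 2-{[2,6-bis(benzyloxy)-4-methoxy-3-methyl-5-(2-methylpropanoyl)phenyl]methyl}-3-methoxy-3-oxopropanoic acid F9. Acid 16 is converted with 1,1'-carbonyldiimidazole into (E)-5-[(tert-butyldimethylsilyl)oxy]-1-(1H-imidazol-1-yl)-3-methoxy-2,7-dimethyloct-2-en-1-one F10. Decarboxylative Claisen condensation of F9 with F10 (MgCl2, Et3N, THF, 40 °C) brings the route back at 20.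

**Further compounds**

F1 | step 14 | racemic methyl (E)-7-hydroxy-5-methoxy-4,9-dimethyl-3-oxodec-4-enoate | CC(C)CC(O)C/C(OC)=C(/C)C(=O)CC(=O)OC
F2 | step 14 | methyl (E)-5-methoxy-4,9-dimethyl-3,7-dioxodec-4-enoate | CC(C)CC(=O)C/C(OC)=C(/C)C(=O)CC(=O)OC
F3 | step 14 | 1-(4,6-dihydroxy-2-methoxy-3-methylphenyl)-3-methylbutan-1-one | COc1c(C)c(O)cc(O)c1C(=O)CC(C)C
F4 | step 8 | racemic 4-methoxy-3-methyl-6-(2-methylpropyl)-5,6-dihydro-2H-pyran-2-one | COC1=C(C)C(=O)OC(CC(C)C)C1
F5 | step 8 | racemic potassium (E)-5-hydroxy-3-methoxy-2,7-dimethyloct-2-enoate | CC(C)CC(O)C/C(OC)=C(/C)C(=O)[O-].[K+]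
F6 | step 8 | racemic tert-butyldimethylsilyl (E)-5-[(tert-butyldimethylsilyl)oxy]-3-methoxy-2,7-dimethyloct-2-enoate | CC(C)CC(O[Si](C)(C)C(C)(C)C)C/C(OC)=C(/C)C(=O)O[Si](C)(C)C(C)(C)C
F7 | step 6 | 5-{[2,6-bis(benzyloxy)-4-methoxy-3-methyl-5-(2-methylpropanoyl)phenyl]methylidene}-2,2-dimethyl-1,3-dioxane-4,6-dione | CC1(C)OC(=O)C(=Cc2c(OCc3ccccc3)c(C)c(OC)c(C(=O)C(C)C)c2OCc2ccccc2)C(=O)O1
F8 | step 6 | 5-{[2,6-bis(benzyloxy)-4-methoxy-3-methyl-5-(2-methylpropanoyl)phenyl]methyl}-2,2-dimethyl-1,3-dioxane-4,6-dione | CC1(C)OC(=O)C(Cc2c(OCc3ccccc3)c(C)c(OC)c(C(=O)C(C)C)c2OCc2ccccc2)C(=O)O1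
F9 | step 6 | racemic 2-{[2,6-bis(benzyloxy)-4-methoxy-3-methyl-5-(2-methylpropanoyl)phenyl]methyl}-3-methoxy-3-oxopropanoic acid | COC(=O)C(Cc1c(OCc2ccccc2)c(C)c(OC)c(C(=O)C(C)C)c1OCc1ccccc1)C(O)=O
F10 | step 6 | racemic (E)-5-[(tert-butyldimethylsilyl)oxy]-1-(1H-imidazol-1-yl)-3-methoxy-2,7-dimethyloct-2-en-1-one | CC(C)CC(O[Si](C)(C)C(C)(C)C)C/C(OC)=C(/C)C(=O)n1ccnc1
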